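**Plan**

Numbering: ring C1–C10 with C4 = C(Me)OH, C5 = CHOH, C6 = CH–O-angelate, C7 = CH bearing C11 (the Me2C–OH carbon), C8 and C9 = CH2–CH2, C10 = CHMe. Enabling feature: the C8–C9 link of the ten-membered ring is two bare methylenes and its neighbours C7 and C10 carry no leaving group, so it can be made as the alkene left when an eleven-membered ring with sulfur between C8 and C9 expels SO2.
Cuts, in order: the O6–acyl ester; C8–C9 (as C8=C9, from the cyclic sulfone); S–C9 (thioether ring closure); the two C11–CH3 bonds; C6–C7 (aldol). The remaining chain C9–C10–C1–C2–C3–C4–C5–C6 with both methyl groups is geraniol.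
Forward: geraniol is worked up at both ends (C4/C5 acetonide and C6 aldehyde; C10 stereocentre and C9 chloride), the aldol adds C7, C8–S and C11, the thiacycloundecane closes at S–C9, is oxidised and protected, and contracts to the cyclodecene. Hydrogenation, selective unmasking, angeloylation and deprotection finish the route.
Stereochemistry: C4 from the Sharpless epoxidation, C5 from Payne inversion of that epoxide, C10 from BINAP-controlled hydrogenation, C6 and C7 from the oxazolidinone-controlled syn aldol; no stereocentre is set on the ring.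

Key step: step 16

Remark on the chemistry: alkene 28 is written Z, the geometry expected for a cyclodecene formed through a cis-fused episulfone, and any E isomer converges on 29 in step 17; acid 12 is taken as a catalogue compound (otherwise one step from 3-sulfanylpropanoic acid and trityl chloride); the facial sense in step 3 rests on the analogy stated there and should be confirmed on the first run.

**Route**

Step 1
Reactants: 1 geraniol, (2E)-3,7-dimethylocta-2,6-dien-1-ol
Product: 2 [(2R,3R)-3-methyl-3-(4-methylpent-3-en-1-yl)oxiran-2-yl]methanol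
Conditions: Ti(Oi-Pr)4 (cat.), D-(−)-diethyl tartrate (cat.), t-BuOOH, 4 Å MS, CH2Cl2, −20 °C
Reagents that add atoms: tert-butyl hydroperoxide, CC(C)(C)OO
Why: Sharpless asymmetric epoxidation, in which the Ti(Oi-Pr)4/tartrate catalyst binds the allylic hydroxyl so that only the C4=C5 alkene is oxidised and the D-tartrate delivers oxygen to the face giving the 4R quaternary centre (kept to the end) together with the C5 configuration that step 4 inverts.

Step 2
Reactants: 2 [(2R,3R)-3-methyl-3-(4-methylpent-3-en-1-yl)oxiran-2-yl]methanol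
Product: 3 (2E)-5-[(2R,3R)-3-(hydroxymethyl)-2-methyloxiran-2-yl]-2-methylpent-2-en-1-ol
Conditions: SeO2 (cat.), t-BuOOH, CH2Cl2, 0 °C → rt
Reagents that add atoms: SeO2 (selenium dioxide), O=[Se]=O; tert-butyl hydroperoxide, CC(C)(C)OO
Why: SeO2 allylic oxidation (ene reaction, then [2,3]-sigmatropic shift) should hydroxylate only the (E)-methyl group of the remaining trisubstituted alkene, giving the C9 alcohol as an E allylic alcohol, because the epoxide end has no allylic C–H and the catalytic variant stops at the alcohol.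

Step 3
Reactants: 3 (2E)-5-[(2R,3R)-3-(hydroxymethyl)-2-methyloxiran-2-yl]-2-methylpent-2-en-1-ol
Product: 4 (2S)-5-[(2R,3R)-3-(hydroxymethyl)-2-methyloxiran-2-yl]-2-methylpentan-1-ol
Conditions: Ru(OAc)2[(S)-BINAP] (cat.), H2 (50 atm), MeOH, rt
Reagents that add atoms: none
Why: Hydroxyl-directed asymmetric hydrogenation of a trisubstituted allylic alcohol (Noyori type), in which the (S)-BINAP ligand should deliver hydrogen to the alkene face that makes C10 S (the same face, relative to the coordinating CH2OH, that turns geraniol into (R)-citronellol), while the epoxide and the non-allylic hydroxyl are untouched.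

Step 4
Reactants: 4 (2S)-5-[(2R,3R)-3-(hydroxymethyl)-2-methyloxiran-2-yl]-2-methylpentan-1-ol
Product: 6 (2R,3R,7S)-3,7-dimethyl-1-(phenylsulfanyl)octane-2,3,8-triol, via terminal epoxide 5 (not isolated)
Conditions: PhSH, NaOH (aq.), t-BuOH, 75 °C
Reagents that add atoms: thiophenol, Sc1ccccc1
Why: Payne rearrangement with thiolate trapping, in which the C6 alkoxide opens the epoxide at C5 with inversion (C4 keeps its oxygen and configuration) and thiophenolate opens the far more reactive terminal epoxide 5 at C6, so the 4,5-diol emerges with the required erythro relationship and C6 carries a handle for oxidation.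

Step 5
Reactants: 6 (2R,3R,7S)-3,7-dimethyl-1-(phenylsulfanyl)octane-2,3,8-triol
Product: 7 (2S)-2-methyl-5-[(4R,5R)-2,2,4-trimethyl-5-[(phenylsulfanyl)methyl]-1,3-dioxolan-4-yl]pentan-1-ol
Conditions: Me2C(OMe)2, CSA (cat.), acetone, rt
Reagents that add atoms: 2,2-dimethoxypropane, COC(C)(C)OC
Why: Acid-catalysed acetonide formation engages the only 1,2-diol (O4/O5) as a dioxolane and leaves the remote primary C9 hydroxyl free, any mixed ketal there being lost on aqueous work-up.

Step 6
Reactants: 7 (2S)-2-methyl-5-[(4R,5R)-2,2,4-trimethyl-5-[(phenylsulfanyl)methyl]-1,3-dioxolan-4-yl]pentan-1-ol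
Product: 8 (4R,5R)-4-[(4S)-5-chloro-4-methylpentyl]-2,2,4-trimethyl-5-[(phenylsulfanyl)methyl]-1,3-dioxolane
Conditions: PPh3, CCl4, CH2Cl2, 40 °C
Reagents that add atoms: tetrachloromethane, ClC(Cl)(Cl)Cl
Why: The Appel reaction converts the primary alcohol into the C9 chloride under neutral conditions, a leaving group chosen because it should survive the Pummerer, boron-aldol and Grignard steps and yield only to the thiolate in step 13.

Step 7
Reactants: 8 (4R,5R)-4-[(4S)-5-chloro-4-methylpentyl]-2,2,4-trimethyl-5-[(phenylsulfanyl)methyl]-1,3-dioxolane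
Product: 9 (4R,5R)-4-[(4S)-5-chloro-4-methylpentyl]-2,2,4-trimethyl-5-[(phenylsulfinyl)methyl]-1,3-dioxolane (both sulfur epimers)
Conditions: NaIO4, MeOH/H2O, 0 °C → rt
Reagents that add atoms: NaIO4 (sodium periodate), [Na+].[O-]I(=O)(=O)=O
Why: NaIO4 oxidises an aryl alkyl sulfide to the sulfoxide without going on to the sulfone, and the mixture of sulfur epimers is of no consequence for the next step.

Step 8
Reactants: 9 (4R,5R)-4-[(4S)-5-chloro-4-methylpentyl]-2,2,4-trimethyl-5-[(phenylsulfinyl)methyl]-1,3-dioxolane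
Product: 11 (4R,5R)-5-[(4S)-5-chloro-4-methylpentyl]-2,2,5-trimethyl-1,3-dioxolane-4-carbaldehyde, via trifluoroacetoxy sulfide 10 (not isolated)
Conditions: (CF3CO)2O, 2,6-lutidine, CH2Cl2, 0 °C; then aq. NaHCO3, 0 °C
Reagents that add atoms: trifluoroacetic anhydride, O=C(OC(=O)C(F)(F)F)C(F)(F)F
Why: The Pummerer rearrangement moves the oxidation level from sulfur to C6 and the resulting O,S-acetal ester hydrolyses in the cold to the C6 aldehyde, with C5 held in the dioxolane ring and exposed only to bicarbonate so that it should not epimerise.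

Step 9
Reactants: 12 3-(tritylsulfanyl)propanoic acid; 13 (4R)-4-benzyl-1,3-oxazolidin-2-one
Product: 15 (4R)-4-benzyl-3-[3-(tritylsulfanyl)propanoyl]-1,3-oxazolidin-2-one, via mixed pivalic anhydride 14 (not isolated)
Conditions: t-BuCOCl, Et3N, THF, −20 °C; then 13, LiCl, rt
Reagents that add atoms: none
Why: N-Acylation of the oxazolidinone through the mixed pivalic anhydride with LiCl activation uses only a weak amine base, which should not trigger β-elimination of the tritylthiolate.

Step 10
Reactants: 11 (4R,5R)-5-[(4S)-5-chloro-4-methylpentyl]-2,2,5-trimethyl-1,3-dioxolane-4-carbaldehyde; 15 (4R)-4-benzyl-3-[3-(tritylsulfanyl)propanoyl]-1,3-oxazolidin-2-one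
Product: 17 (4R)-4-benzyl-3-[(2R,3R)-3-[(4S,5R)-5-[(4S)-5-chloro-4-methylpentyl]-2,2,5-trimethyl-1,3-dioxolan-4-yl]-3-hydroxy-2-[(tritylsulfanyl)methyl]propanoyl]-1,3-oxazolidin-2-one, via Z dibutylboron enolate 16 (not isolated)
Conditions: Bu2BOTf, i-Pr2NEt, CH2Cl2, −78 → 0 °C; then 11, −78 → 0 °C; pH 7 buffer/MeOH work-up
Reagents that add atoms: none
Why: Evans syn aldol reaction through the Z boron enolate and a closed chair transition state, in which the (R)-benzyl auxiliary fixes the enolate face and so sets C7 and C6 (both R, syn) in the required sense, reagent control being expected to override the facial bias of the α-alkoxy aldehyde, while the covalent boron enolate should resist loss of the β-thio group and the peroxide-free work-up spares the thioether.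

Step 11
Reactants: 17 the aldol adduct of step 10
Product: 18 methyl (2R,3R)-3-[(4S,5R)-5-[(4S)-5-chloro-4-methylpentyl]-2,2,5-trimethyl-1,3-dioxolan-4-yl]-3-hydroxy-2-[(tritylsulfanyl)methyl]propanoate
Conditions: MeMgBr, MeOH, CH2Cl2, 0 °C
Reagents that add atoms: methanol, CO
Why: Transesterification with MeOMgBr formed in the flask releases the auxiliary for recovery under conditions mild enough to avoid retro-aldol cleavage and β-elimination.

Step 12
Reactants: 18 the methyl ester of step 11
Product: 20 (1R,2R)-1-[(4S,5R)-5-[(4S)-5-chloro-4-methylpentyl]-2,2,5-trimethyl-1,3-dioxolan-4-yl]-3-methyl-2-[(tritylsulfanyl)methyl]butane-1,3-diol, via methyl ketone 19 (not isolated)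
Conditions: MeMgBr (excess), THF, 0 °C → rt
Reagents that add atoms: MeMgBr (methylmagnesium bromide), C[Mg]Br
Why: Double Grignard addition to the ester builds the C11 dimethyl carbinol, the C6 hydroxyl being masked in the flask as its bromomagnesium alkoxide and the primary chloride and trityl thioether being inert to MeMgBr.

Step 13
Reactants: 20 the trityl thioether diol of step 12
Product: 22 (3R,4R,5S,6R,10S)-3-(2-hydroxypropan-2-yl)-6,10-dimethyl-5,6-O-isopropylidene-1-thiacycloundecane-4,5,6-triol, via thiol 21 (not isolated)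
Conditions: TFA (5% v/v), Et3SiH, CH2Cl2, 0 °C; evaporate; then Cs2CO3, DMF (degassed, high dilution, slow addition), 60 °C
Reagents that add atoms: none
Why: Acidolysis of the S-trityl group with silane trapping of the trityl cation frees the C8 thiol, whose thiolate closes the eleven-membered ring by intramolecular SN2 displacement of the primary C9 chloride, a C–S closure that tolerates medium rings far better than a C–C closure and that high dilution should keep ahead of oligomer formation.

Step 14
Reactants: 22 the cyclic sulfide diol of step 13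
Product: 24 the corresponding 1,1-dioxide (cyclic sulfone diol), via sulfoxide 23 (not isolated)
Conditions: mCPBA (2.2 equiv), NaHCO3, CH2Cl2, 0 °C → rt
Reagents that add atoms: 3-chloroperoxybenzoic acid, OOC(=O)c1cccc(Cl)c1
Why: Peracid oxidation takes the dialkyl sulfide through the sulfoxide to the sulfone, the other functions being alcohols and a buffered acetonide that do not react.

Step 15
Reactants: 24 the cyclic sulfone diol of step 14
Product: 25 eleven-membered cyclic sulfone bis-acetonide (sulfur between C8 and C9; O4/O5 isopropylidene dioxolane; O6/O11 isopropylidene 1,3-dioxane)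
Conditions: 2-methoxypropene, PPTS (cat.), CH2Cl2, 0 °C → rt
Reagents that add atoms: 2-methoxypropene, COC(C)=C
Why: Kinetic acetonide formation with the enol ether bridges the secondary O6 and tertiary O11 hydroxyls as a 1,3-dioxane, so that no free hydroxyl meets the strongly basic halogenating medium of the next step.

Step 16
Reactants: 25 eleven-membered cyclic sulfone bis-acetonide
Product: 28 (8Z)-cyclodec-8-ene bis-acetonide (C8=C9 in the ten-membered ring; both acetonides unchanged), via α-bromosulfone 26 (not isolated), via episulfone 27 (not isolated)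
Conditions: KOH/Al2O3, CBr2F2, t-BuOH/CH2Cl2, 0 °C → rt
Reagents that add atoms: none
Why: Ramberg–Bäcklund reaction in its one-flask halogenative form: KOH on alumina deprotonates a sulfone α-carbon (C9 or C8, the only acidic C–H in 25), the carbanion takes bromine from CBr2F2 to give 26, and the α'-carbanion displaces bromide in a 1,3-elimination to episulfone 27, which loses SO2 cheletropically to leave C8=C9. The closest known chemistry is the contraction of medium and large cyclic sulfones to cycloalkenes under these conditions. The ten-membered carbocycle is closed by ring contraction and not end to end: the C8–C9 bond forms in a 3-exo-tet displacement inside the eleven-membered ring and the carbocycle appears when sulfur leaves, so the cost of the medium ring was paid in the easier C–S closure of step 13. No stereocentre is created (C8 and C9 become sp2 and the alkene geometry is erased in step 17), and C7 and C10, which are β to sulfur and carry no acidifying group, cannot epimerise. The step needs only chemoselectivity, which the substrate supplies: both acetals are inert to KOH, there is no leaving group on C7 or C10 for an E1cB pathway, and the two hydroxyls that could intercept difluorocarbene are tied up in the dioxane.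

Step 17
Reactants: 28 (8Z)-cyclodec-8-ene bis-acetonide
Product: 29 cyclodecane bis-acetonide (C8–C9 saturated)
Conditions: H2 (1 atm), Pd/C, EtOAc, rt
Reagents that add atoms: none
Why: Heterogeneous hydrogenation saturates the disubstituted C8=C9 alkene of either geometry, and since no C–O bond is allylic and no new stereocentre arises the step is a plain reduction.

Step 18
Reactants: 29 cyclodecane bis-acetonide
Product: 30 (4R,5S,6R,7R,10S)-7-(2-hydroxypropan-2-yl)-4,10-dimethyl-4,5-O-isopropylidenecyclodecane-4,5,6-triol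
Conditions: PPTS, MeOH, 0 °C → rt
Reagents that add atoms: none
Why: Acid-catalysed transketalisation removes the six-membered acetonide selectively, because a 1,3-dioxane acetonide, here further strained by the syn-axial methyl groups of its 2,2,4,4-tetramethyl pattern, is cleaved much faster than the five-membered 4,5-acetonide.

Step 19
Reactants: 30 the diol mono-acetonide of step 18; 31 angelic acid, (2Z)-2-methylbut-2-enoic acid
Product: 33 the O6 angelate of 30 (4,5-acetonide retained), via mixed anhydride 32 (not isolated)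
Conditions: 2,4,6-trichlorobenzoyl chloride, Et3N, toluene, rt; then 30, 80 °C
Reagents that add atoms: none
Why: Yamaguchi-type esterification through the mixed anhydride of angelic acid, run without a nucleophilic catalyst so that the Z alkene does not isomerise to the tiglate, acylates the secondary O6 hydroxyl while the tertiary O11 hydroxyl is too hindered to react.

Step 20
Reactants: 33 the angelate acetonide of step 19
Product: 34 the target, (1R,2S,3R,7S,10R)-2,3-dihydroxy-10-(2-hydroxypropan-2-yl)-3,7-dimethylcyclodecyl (2Z)-2-methylbut-2-enoate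
Conditions: TFA/H2O/THF (1:1:4), 0 °C → rt
Reagents that add atoms: none
Why: Mild aqueous acid hydrolyses the remaining dioxolane to release the C4 and C5 hydroxyls, conditions under which an angelate next to free hydroxyls is expected to survive without Z/E isomerisation or acyl migration if the reaction is stopped at conversion.

**Compound list**

1 | geraniol, (2E)-3,7-dimethylocta-2,6-dien-1-ol | CC(C)=CCC/C(C)=C/CO | starting material
2 | [(2R,3R)-3-methyl-3-(4-methylpent-3-en-1-yl)oxiran-2-yl]methanol | CC(C)=CCC[C@@]1(C)O[C@@H]1CO | intermediate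
3 | (2E)-5-[(2R,3R)-3-(hydroxymethyl)-2-methyloxiran-2-yl]-2-methylpent-2-en-1-ol | OC/C(C)=C/CC[C@@]1(C)O[C@@H]1CO | intermediate
4 | (2S)-5-[(2R,3R)-3-(hydroxymethyl)-2-methyloxiran-2-yl]-2-methylpentan-1-ol | OC[C@@H](C)CCC[C@@]1(C)O[C@@H]1CO | intermediate
5 | (2R,6S)-6-methyl-2-[(2S)-oxiran-2-yl]heptane-2,7-diol (not isolated) | OC[C@@H](C)CCC[C@@](C)(O)[C@@H]1CO1 | intermediate
6 | (2R,3R,7S)-3,7-dimethyl-1-(phenylsulfanyl)octane-2,3,8-triol | OC[C@@H](C)CCC[C@@](C)(O)[C@@H](O)CSc1ccccc1 | intermediate
7 | (2S)-2-methyl-5-[(4R,5R)-2,2,4-trimethyl-5-[(phenylsulfanyl)methyl]-1,3-dioxolan-4-yl]pentan-1-ol | OC[C@@H](C)CCC[C@@]1(C)OC(C)(C)O[C@H]1CSc1ccccc1 | intermediate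
8 | (4R,5R)-4-[(4S)-5-chloro-4-methylpentyl]-2,2,4-trimethyl-5-[(phenylsulfanyl)methyl]-1,3-dioxolane | ClC[C@@H](C)CCC[C@@]1(C)OC(C)(C)O[C@H]1CSc1ccccc1 | intermediate
9 | (4R,5R)-4-[(4S)-5-chloro-4-methylpentyl]-2,2,4-trimethyl-5-[(phenylsulfinyl)methyl]-1,3-dioxolane (both sulfur epimers) | ClC[C@@H](C)CCC[C@@]1(C)OC(C)(C)O[C@H]1CS(=O)c1ccccc1 | intermediate
10 | [(4R,5R)-5-[(4S)-5-chloro-4-methylpentyl]-2,2,5-trimethyl-1,3-dioxolan-4-yl](phenylsulfanyl)methyl trifluoroacetate (not isolated) | ClC[C@@H](C)CCC[C@@]1(C)OC(C)(C)O[C@H]1C(OC(=O)C(F)(F)F)Sc1ccccc1 | intermediate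
11 | (4R,5R)-5-[(4S)-5-chloro-4-methylpentyl]-2,2,5-trimethyl-1,3-dioxolane-4-carbaldehyde | ClC[C@@H](C)CCC[C@@]1(C)OC(C)(C)O[C@H]1C=O | intermediate
12 | 3-(tritylsulfanyl)propanoic acid | OC(=O)CCSC(c1ccccc1)(c1ccccc1)c1ccccc1 | starting material
13 | (4R)-4-benzyl-1,3-oxazolidin-2-one | O=C1N[C@H](Cc2ccccc2)CO1 | starting material
14 | pivalic 3-(tritylsulfanyl)propanoic anhydride (not isolated) | CC(C)(C)C(=O)OC(=O)CCSC(c1ccccc1)(c1ccccc1)c1ccccc1 | intermediate
15 | (4R)-4-benzyl-3-[3-(tritylsulfanyl)propanoyl]-1,3-oxazolidin-2-one | O=C(CCSC(c1ccccc1)(c1ccccc1)c1ccccc1)N1[C@H](Cc2ccccc2)COC1=O | intermediate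
16 | Z dibutylboron enolate of 15 (not isolated) | CCCCB(CCCC)O/C(=C\CSC(c1ccccc1)(c1ccccc1)c1ccccc1)N1[C@H](Cc2ccccc2)COC1=O | intermediate
17 | (4R)-4-benzyl-3-[(2R,3R)-3-[(4S,5R)-5-[(4S)-5-chloro-4-methylpentyl]-2,2,5-trimethyl-1,3-dioxolan-4-yl]-3-hydroxy-2-[(tritylsulfanyl)methyl]propanoyl]-1,3-oxazolidin-2-one | ClC[C@@H](C)CCC[C@@]1(C)OC(C)(C)O[C@H]1[C@H](O)[C@@H](CSC(c2ccccc2)(c2ccccc2)c2ccccc2)C(=O)N2[C@H](Cc3ccccc3)COC2=O | intermediate
18 | methyl (2R,3R)-3-[(4S,5R)-5-[(4S)-5-chloro-4-methylpentyl]-2,2,5-trimethyl-1,3-dioxolan-4-yl]-3-hydroxy-2-[(tritylsulfanyl)methyl]propanoate | ClC[C@@H](C)CCC[C@@]1(C)OC(C)(C)O[C@H]1[C@H](O)[C@@H](CSC(c2ccccc2)(c2ccccc2)c2ccccc2)C(=O)OC | intermediate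
19 | (3R,4R)-4-[(4S,5R)-5-[(4S)-5-chloro-4-methylpentyl]-2,2,5-trimethyl-1,3-dioxolan-4-yl]-4-hydroxy-3-[(tritylsulfanyl)methyl]butan-2-one (not isolated) | ClC[C@@H](C)CCC[C@@]1(C)OC(C)(C)O[C@H]1[C@H](O)[C@@H](CSC(c2ccccc2)(c2ccccc2)c2ccccc2)C(C)=O | intermediate
20 | (1R,2R)-1-[(4S,5R)-5-[(4S)-5-chloro-4-methylpentyl]-2,2,5-trimethyl-1,3-dioxolan-4-yl]-3-methyl-2-[(tritylsulfanyl)methyl]butane-1,3-diol | ClC[C@@H](C)CCC[C@@]1(C)OC(C)(C)O[C@H]1[C@H](O)[C@@H](CSC(c2ccccc2)(c2ccccc2)c2ccccc2)C(C)(C)O | intermediate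
21 | (1R,2R)-1-[(4S,5R)-5-[(4S)-5-chloro-4-methylpentyl]-2,2,5-trimethyl-1,3-dioxolan-4-yl]-3-methyl-2-(sulfanylmethyl)butane-1,3-diol (not isolated) | ClC[C@@H](C)CCC[C@@]1(C)OC(C)(C)O[C@H]1[C@H](O)[C@@H](CS)C(C)(C)O | intermediate
22 | (3R,4R,5S,6R,10S)-3-(2-hydroxypropan-2-yl)-6,10-dimethyl-5,6-O-isopropylidene-1-thiacycloundecane-4,5,6-triol (S1 lies between C8 and C9 of the plan numbering) | O[C@@H]1[C@H](C(C)(C)O)CSC[C@@H](C)CCC[C@@]2(C)OC(C)(C)O[C@@H]12 | intermediate
23 | 1-oxide of 22 (both sulfur epimers; not isolated) | O[C@@H]1[C@H](C(C)(C)O)CS(=O)C[C@@H](C)CCC[C@@]2(C)OC(C)(C)O[C@@H]12 | intermediate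
24 | 1,1-dioxide of 22 (cyclic sulfone diol) | O[C@@H]1[C@H](C(C)(C)O)CS(=O)(=O)C[C@@H](C)CCC[C@@]2(C)OC(C)(C)O[C@@H]12 | intermediate
25 | eleven-membered cyclic sulfone bis-acetonide (24 with O6 and O11 bridged by isopropylidene as a 1,3-dioxane) | CC1(C)O[C@@H]2[C@H](C(C)(C)O1)CS(=O)(=O)C[C@@H](C)CCC[C@@]3(C)OC(C)(C)O[C@@H]23 | intermediate
26 | 9-bromo derivative of 25 (α-bromosulfone; drawn at C9 though the C8 regioisomer converges; not isolated) | CC1(C)O[C@@H]2[C@H](C(C)(C)O1)CS(=O)(=O)C(Br)[C@@H](C)CCC[C@@]3(C)OC(C)(C)O[C@@H]23 | intermediate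
27 | episulfone (thiirane 1,1-dioxide spanning C8 and C9 of the ten-membered ring; not isolated) | CC1(C)O[C@@H]2[C@H](C(C)(C)O1)C4C(S4(=O)=O)[C@@H](C)CCC[C@@]3(C)OC(C)(C)O[C@@H]23 | intermediate
28 | (8Z)-cyclodec-8-ene bis-acetonide (O4/O5 dioxolane; O6/O11 dioxane) | CC1(C)O[C@@H]2[C@H](C(C)(C)O1)/C=C\[C@@H](C)CCC[C@@]3(C)OC(C)(C)O[C@@H]23 | intermediate
29 | cyclodecane bis-acetonide (28 with C8–C9 saturated) | CC1(C)O[C@@H]2[C@H](C(C)(C)O1)CC[C@@H](C)CCC[C@@]3(C)OC(C)(C)O[C@@H]23 | intermediate
30 | (4R,5S,6R,7R,10S)-7-(2-hydroxypropan-2-yl)-4,10-dimethyl-4,5-O-isopropylidenecyclodecane-4,5,6-triol | O[C@@H]1[C@H](C(C)(C)O)CC[C@@H](C)CCC[C@@]2(C)OC(C)(C)O[C@@H]12 | intermediate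
31 | angelic acid, (2Z)-2-methylbut-2-enoic acid | C/C=C(/C)C(O)=O | starting material
32 | angelic 2,4,6-trichlorobenzoic anhydride (not isolated) | C/C=C(/C)C(=O)OC(=O)c1c(Cl)cc(Cl)cc1Cl | intermediate
33 | O6 angelate of 30 (4,5-acetonide retained) | C/C=C(/C)C(=O)O[C@@H]1[C@H](C(C)(C)O)CC[C@@H](C)CCC[C@@]2(C)OC(C)(C)O[C@@H]12 | intermediate
34 | (1R,2S,3R,7S,10R)-2,3-dihydroxy-10-(2-hydroxypropan-2-yl)-3,7-dimethylcyclodecyl (2Z)-2-methylbut-2-enoate (4R,5S,6R,7R,10S in the plan numbering) | C/C=C(/C)C(=O)O[C@@H]1[C@H](C(C)(C)O)CC[C@@H](C)CCC[C@@](C)(O)[C@H]1O | target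

**Step count and risks**

Total: 20 steps. Longest linear sequence: 19 steps (steps 1–8 and 10–20 from geraniol); step 9 is the side branch.

Most likely to fail:

1. Step 13 (ring closure). Intermolecular S-alkylation to oligomers and oxidative disulfide formation may outrun the strained eleven-membered closure. The fallback sets out from 20 and returns at 22. The chloride of 20 is displaced with triphenylmethanethiol (Cs2CO3, DMF) to give the bis(tritylsulfanyl) diol F1. Iodine in pyridine-buffered MeOH/CH2Cl2 at high dilution removes both trityl groups oxidatively and closes the easier S–S bond to the twelve-membered cyclic disulfide F2. Heating F2 with P(NEt2)3 in toluene excises one sulfur (aminophosphine desulfurisation of a dialkyl disulfide) and contracts the ring to sulfide 22.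

2. Step 16 (key step). Polybromination and carbene-derived side reactions in the one-flask protocol, or slow episulfone closure in the hindered, doubly acetal-fused ring, may consume the sulfone. The fallback sets out from 25 and returns at 28, with halogenation and extrusion separated. Sulfone 25 is lithiated with n-BuLi in THF at −78 °C and quenched with C2Cl6 to give the isolated α-chlorosulfone F3. Treating F3 with t-BuOK in THF brings about the 1,3-elimination and loss of SO2 to give 28.

3. Step 10 (aldol). Enolisation may be followed by E1cB loss of tritylthiolate, destroying imide 15 before it adds to the hindered aldehyde. The fallback sets out from 13 (with 11 unchanged) and returns at 22 by way of thiol 21; sulfur is brought in after the C–C bond is made.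
   - Oxazolidinone 13 is acylated with commercial 3-(benzyloxy)propanoic acid (t-BuCOCl, Et3N, LiCl) to the benzyloxy imide F4, whose β-alkoxy group is a far poorer leaving group.
   - The same boron aldol with 11 gives the adduct F5.
   - MeOMgBr gives the methyl ester F6, and excess MeMgBr gives the benzyloxy diol F7.
   - Hydrogenolysis (H2, Pd/C, EtOAc) frees the primary C8 hydroxyl in the triol F8.
   - A Mitsunobu reaction with thioacetic acid (PPh3, DIAD) at that primary hydroxyl gives the thioacetate F9.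
   - K2CO3 in degassed MeOH at high dilution cleaves the thioester, and the liberated thiolate of 21 closes onto C9 to give 22.

**Further compounds**

F1 | step 13 | (1R,2R)-1-[(4S,5R)-2,2,5-trimethyl-5-[(4S)-4-methyl-5-(tritylsulfanyl)pentyl]-1,3-dioxolan-4-yl]-3-methyl-2-[(tritylsulfanyl)methyl]butane-1,3-diol | c1ccccc1C(c1ccccc1)(c1ccccc1)SC[C@@H](C)CCC[C@@]1(C)OC(C)(C)O[C@H]1[C@H](O)[C@@H](CSC(c2ccccc2)(c2ccccc2)c2ccccc2)C(C)(C)O
F2 | step 13 | twelve-membered cyclic disulfide diol (22 with S–S in place of S; 4,5-acetonide) | O[C@@H]1[C@H](C(C)(C)O)CSSC[C@@H](C)CCC[C@@]2(C)OC(C)(C)O[C@@H]12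
F3 | step 16 | 9-chloro derivative of sulfone bis-acetonide 25 (α-chlorosulfone) | CC1(C)O[C@@H]2[C@H](C(C)(C)O1)CS(=O)(=O)C(Cl)[C@@H](C)CCC[C@@]3(C)OC(C)(C)O[C@@H]23
F4 | step 10 | (4R)-4-benzyl-3-[3-(benzyloxy)propanoyl]-1,3-oxazolidin-2-one | O=C(CCOCc1ccccc1)N1[C@H](Cc2ccccc2)COC1=O
F5 | step 10 | (4R)-4-benzyl-3-[(2R,3R)-2-[(benzyloxy)methyl]-3-[(4S,5R)-5-[(4S)-5-chloro-4-methylpentyl]-2,2,5-trimethyl-1,3-dioxolan-4-yl]-3-hydroxypropanoyl]-1,3-oxazolidin-2-one | ClC[C@@H](C)CCC[C@@]1(C)OC(C)(C)O[C@H]1[C@H](O)[C@@H](COCc2ccccc2)C(=O)N2[C@H](Cc3ccccc3)COC2=O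
F6 | step 10 | methyl (2R,3R)-2-[(benzyloxy)methyl]-3-[(4S,5R)-5-[(4S)-5-chloro-4-methylpentyl]-2,2,5-trimethyl-1,3-dioxolan-4-yl]-3-hydroxypropanoate | ClC[C@@H](C)CCC[C@@]1(C)OC(C)(C)O[C@H]1[C@H](O)[C@@H](COCc2ccccc2)C(=O)OC
F7 | step 10 | (1R,2R)-2-[(benzyloxy)methyl]-1-[(4S,5R)-5-[(4S)-5-chloro-4-methylpentyl]-2,2,5-trimethyl-1,3-dioxolan-4-yl]-3-methylbutane-1,3-diol | ClC[C@@H](C)CCC[C@@]1(C)OC(C)(C)O[C@H]1[C@H](O)[C@@H](COCc2ccccc2)C(C)(C)O
F8 | step 10 | (1R,2R)-1-[(4S,5R)-5-[(4S)-5-chloro-4-methylpentyl]-2,2,5-trimethyl-1,3-dioxolan-4-yl]-2-(hydroxymethyl)-3-methylbutane-1,3-diol | ClC[C@@H](C)CCC[C@@]1(C)OC(C)(C)O[C@H]1[C@H](O)[C@@H](CO)C(C)(C)O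
F9 | step 10 | S-[(2R,3R)-3-[(4S,5R)-5-[(4S)-5-chloro-4-methylpentyl]-2,2,5-trimethyl-1,3-dioxolan-4-yl]-3-hydroxy-2-(2-hydroxypropan-2-yl)propyl] ethanethioate | ClC[C@@H](C)CCC[C@@]1(C)OC(C)(C)O[C@H]1[C@H](O)[C@@H](CSC(C)=O)C(C)(C)O
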